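**Strategy.** The route rests on cutting the C3–C4 bond of the pyranone (ring C). These two adjacent oxygen-bearing carbons are, at the dihydro level, an α-ketol, which an umpoled aldehyde can assemble. A triazolylidene carbene turns the aryl aldehyde of a dialdehyde into an acyl anion equivalent that adds to the second formyl group, closing ring C and installing the C4 ketone and the C3 hydroxyl in one catalytic operation. The precursor is a 2,6-dioxygenated benzaldehyde whose ether oxygen (future O1) already carries C2 with the ring B aryl group and an aldehyde (future C3). Oxidation to the flavonol, 3-O-sulfation and debenzylation finish the synthesis.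

Key step: step 7

Remark: all chiral intermediates are racemic, since C2 and C3 become trigonal in the flavonol; the target is taken as the free hydrogen sulfate as drawn, released from its triethylammonium salt by proton exchange in the last operation (it is best stored cold or as a salt).

**Step 1**
Reactants: 1 2,4,6-trihydroxybenzaldehyde
Product: 2 2,6-dihydroxy-4-methoxybenzaldehyde
Conditions: Me2SO4 (1.0 equiv), K2CO3 (1.0 equiv), acetone, 0 °C to rt
Reagents that add atoms: dimethyl sulfate, COS(=O)(=O)OC
Why: The 4-hydroxyl is the most acidic and the only one not chelated to the formyl group, so one equivalent of base and alkylating agent should methylate it selectively in a Williamson ether synthesis.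

**Step 2**
Reactants: 2 2,6-dihydroxy-4-methoxybenzaldehyde
Product: 3 2-benzyloxy-6-hydroxy-4-methoxybenzaldehyde
Conditions: BnBr (1.05 equiv), K2CO3, acetone, reflux
Reagents that add atoms: benzyl bromide, BrCc1ccccc1
Why: The substrate is symmetric, so Williamson mono-benzylation can give only one ether, and the remaining hydroxyl is then locked in a hydrogen bond to the aldehyde and should resist a second alkylation.

**Step 3**
Reactants: 4 racemic 4-hydroxy-3-methoxymandelic acid
Product: 5 racemic benzyl 2-(4-benzyloxy-3-methoxyphenyl)-2-hydroxyacetate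
Conditions: BnBr (2.2 equiv), K2CO3, DMF, rt
Reagents that add atoms: benzyl bromide, BrCc1ccccc1
Why: Carbonate deprotonates only the phenol and the carboxylic acid, so SN2 benzylation (Williamson etherification plus carboxylate alkylation) should leave the secondary alcohol free for the next step.

**Step 4**
Reactants: 3 2-benzyloxy-6-hydroxy-4-methoxybenzaldehyde; 5 racemic benzyl 2-(4-benzyloxy-3-methoxyphenyl)-2-hydroxyacetate
Product: 6 racemic benzyl 2-(3-benzyloxy-2-formyl-5-methoxyphenoxy)-2-(4-benzyloxy-3-methoxyphenyl)acetate
Conditions: PPh3, DIAD, THF, 0 °C to rt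
Reagents that add atoms: none
Why: In this Mitsunobu reaction the acidic ortho-formyl phenol displaces the activated benzylic α-hydroxy ester, which has no β-hydrogen to eliminate; the centre is inverted but racemic, so O1–C2 is formed without any stereochemical demand.

**Step 5**
Reactants: 6 racemic benzyl 2-(3-benzyloxy-2-formyl-5-methoxyphenoxy)-2-(4-benzyloxy-3-methoxyphenyl)acetate
Product: 7 racemic 2-[3-benzyloxy-2-(hydroxymethyl)-5-methoxyphenoxy]-2-(4-benzyloxy-3-methoxyphenyl)ethan-1-ol
Conditions: LiAlH4, THF, 0 °C; then aq. sodium potassium tartrate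
Reagents that add atoms: none
Why: Hydride reduction takes the aryl aldehyde and the benzyl ester to the two primary alcohols while aryl and benzyl ethers are inert, and the non-acidic work-up protects the acid-sensitive trialkoxybenzyl alcohol.

**Step 6**
Reactants: 7 racemic 2-[3-benzyloxy-2-(hydroxymethyl)-5-methoxyphenoxy]-2-(4-benzyloxy-3-methoxyphenyl)ethan-1-ol
Product: 8 racemic 2-benzyloxy-6-[1-(4-benzyloxy-3-methoxyphenyl)-2-oxoethoxy]-4-methoxybenzaldehyde
Conditions: Dess–Martin periodinane (DMP, 2.5 equiv), pyridine, CH2Cl2, 0 °C to rt; used crude at once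
Reagents that add atoms: none
Why: Dess–Martin oxidation under pyridine-buffered, anhydrous conditions should take both primary alcohols to the aldehyde level and no further, and the crude dialdehyde is used directly because its C2–H is acidic and the centre is labile.

**Step 7**
Reactants: 8 racemic 2-benzyloxy-6-[1-(4-benzyloxy-3-methoxyphenyl)-2-oxoethoxy]-4-methoxybenzaldehyde
Product: 9 racemic trans-5-benzyloxy-2-(4-benzyloxy-3-methoxyphenyl)-3-hydroxy-7-methoxychroman-4-one
Conditions: 2-(pentafluorophenyl)-6,7-dihydro-5H-pyrrolo[2,1-c][1,2,4]triazol-2-ium tetrafluoroborate (15 mol%), iPr2NEt (15 mol%), THF, rt, argon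
Reagents that add atoms: none
Why: The triazolylidene released by the amine adds to the aryl aldehyde, proton transfer gives the aryl-conjugated enaminol (acyl anion equivalent), and this carbon attacks the neighbouring aliphatic formyl group before the catalyst is expelled, so C3–C4 and the α-ketol form in one catalytic operation. The closest known reaction type is the carbene-catalysed intramolecular crossed benzoin reaction that converts 2-(2-oxoalkoxy)benzaldehydes into 3-hydroxychroman-4-ones, together with the azolium-catalysed cyclisation of dialdehydes to cyclic acyloins. The dihydropyranone ring closes in a 6-exo-trig mode. The new C3 stereocentre is set under thermodynamic control relative to C2, which equilibrates through the enolisable aldehyde before closure while C3 can equilibrate through the ketone enol afterwards, so the 2,3-diequatorial trans racemate should dominate; neither centre survives step 8. The selectivity needed is that the aryl aldehyde, not the aliphatic one, becomes the acyl anion; the aliphatic aldehyde carries an aryl and an aryloxy group on its α-carbon, which hinders carbene addition and enaminol formation there while leaving it a good electrophile, and the product is an aryl ketone conjugated to the trioxygenated ring, the thermodynamic sink of the reversible benzoin manifold. Any 4-hydroxy-3-keto regioisomer or cis isomer would give the same dione in step 8.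

**Step 8**
Reactants: 9 racemic trans-5-benzyloxy-2-(4-benzyloxy-3-methoxyphenyl)-3-hydroxy-7-methoxychroman-4-one
Product: 11 5-benzyloxy-2-(4-benzyloxy-3-methoxyphenyl)-3-hydroxy-7-methoxy-4H-chromen-4-one, via 3,4-dione tautomer 10 (not isolated)
Conditions: DMP (1.1 equiv), CH2Cl2, 0 °C to rt
Reagents that add atoms: none
Why: Dess–Martin oxidation of the secondary carbinol gives the 3,4-dione, whose doubly activated C2–H enolises at once to the aromatic 4-pyranone, so both stereocentres vanish, and the oxidant is kept near one equivalent to spare the enol product.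

**Step 9**
Reactants: 11 5-benzyloxy-2-(4-benzyloxy-3-methoxyphenyl)-3-hydroxy-7-methoxy-4H-chromen-4-one
Product: 12 triethylammonium 5-benzyloxy-2-(4-benzyloxy-3-methoxyphenyl)-7-methoxy-4-oxo-4H-chromen-3-yl sulfate
Conditions: SO3·NEt3 (5 equiv), Et3N, DMF, 55 °C
Reagents that add atoms: sulfur trioxide–triethylamine complex, CC[N+](CC)(CC)S(=O)(=O)[O-]
Why: The 3-hydroxyl is the only free hydroxyl, so O-sulfation with the amine–sulfur trioxide complex can occur only there, and the product should be isolable as a stable triethylammonium salt.

**Step 10**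
Reactants: 12 triethylammonium 5-benzyloxy-2-(4-benzyloxy-3-methoxyphenyl)-7-methoxy-4-oxo-4H-chromen-3-yl sulfate
Product: 14 rhamnazin 3-O-sulfate (5-hydroxy-2-(4-hydroxy-3-methoxyphenyl)-7-methoxy-4-oxo-4H-chromen-3-yl hydrogen sulfate), via triethylammonium rhamnazin 3-O-sulfate 13 (not isolated)
Conditions: H2 (1 atm), 10% Pd/C, THF–MeOH, rt; filter; sulfonic acid cation-exchange resin (H+ form), MeOH–H2O, 0 °C; freeze-dry
Reagents that add atoms: none
Why: Catalytic hydrogenolysis should cleave both benzyl ethers while the sulfate monoester anion and the tetrasubstituted C2=C3 bond of the pyranone are not reduced at atmospheric pressure, and brief cold cation exchange then gives the acid form without hydrolysing the sulfate.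

**Compound list**
1 | 2,4,6-trihydroxybenzaldehyde | O=Cc1c(O)cc(O)cc1O | starting material
2 | 2,6-dihydroxy-4-methoxybenzaldehyde | COc1cc(O)c(C=O)c(O)c1 | intermediate
3 | 2-benzyloxy-6-hydroxy-4-methoxybenzaldehyde | COc1cc(O)c(C=O)c(OCc2ccccc2)c1 | intermediate
4 | racemic 4-hydroxy-3-methoxymandelic acid (vanillylmandelic acid) | COc1cc(C(O)C(=O)O)ccc1O | starting material
5 | racemic benzyl 2-(4-benzyloxy-3-methoxyphenyl)-2-hydroxyacetate | COc1cc(C(O)C(=O)OCc2ccccc2)ccc1OCc1ccccc1 | intermediate
6 | racemic benzyl 2-(3-benzyloxy-2-formyl-5-methoxyphenoxy)-2-(4-benzyloxy-3-methoxyphenyl)acetate | O=Cc1c(OCc2ccccc2)cc(OC)cc1OC(C(=O)OCc1ccccc1)c1ccc(OCc2ccccc2)c(OC)c1 | intermediate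
7 | racemic 2-[3-benzyloxy-2-(hydroxymethyl)-5-methoxyphenoxy]-2-(4-benzyloxy-3-methoxyphenyl)ethan-1-ol | OCc1c(OCc2ccccc2)cc(OC)cc1OC(CO)c1ccc(OCc2ccccc2)c(OC)c1 | intermediate
8 | racemic 2-benzyloxy-6-[1-(4-benzyloxy-3-methoxyphenyl)-2-oxoethoxy]-4-methoxybenzaldehyde | O=CC(Oc1cc(OC)cc(OCc2ccccc2)c1C=O)c1ccc(OCc2ccccc2)c(OC)c1 | intermediate
9 | racemic trans-5-benzyloxy-2-(4-benzyloxy-3-methoxyphenyl)-3-hydroxy-7-methoxychroman-4-one (2R,3R enantiomer drawn) | COc1cc(ccc1OCc1ccccc1)[C@@H]1[C@H](C(=O)c2c(OCc3ccccc3)cc(OC)cc2O1)O | intermediate
10 | racemic 5-benzyloxy-2-(4-benzyloxy-3-methoxyphenyl)-7-methoxychromane-3,4-dione (not isolated) | COc1cc(ccc1OCc1ccccc1)C1Oc2cc(OC)cc(OCc3ccccc3)c2C(=O)C1=O | intermediate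
11 | 5-benzyloxy-2-(4-benzyloxy-3-methoxyphenyl)-3-hydroxy-7-methoxy-4H-chromen-4-one | COc1cc(OCc2ccccc2)c2c(=O)c(O)c(-c3ccc(OCc4ccccc4)c(OC)c3)oc2c1 | intermediate
12 | triethylammonium 5-benzyloxy-2-(4-benzyloxy-3-methoxyphenyl)-7-methoxy-4-oxo-4H-chromen-3-yl sulfate | COc1cc(OCc2ccccc2)c2c(=O)c(OS(=O)(=O)[O-])c(-c3ccc(OCc4ccccc4)c(OC)c3)oc2c1.CC[NH+](CC)CC | intermediate
13 | triethylammonium rhamnazin 3-O-sulfate (not isolated) | COc1cc(O)c2c(=O)c(OS(=O)(=O)[O-])c(-c3ccc(O)c(OC)c3)oc2c1.CC[NH+](CC)CC | intermediate
14 | rhamnazin 3-O-sulfate | COc1cc(O)c2c(=O)c(OS(=O)(=O)O)c(-c3ccc(O)c(OC)c3)oc2c1 | target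

**Totals.** Total step count: 10. Longest linear sequence: 9 steps (steps 1, 2 and 4 to 10).

**Steps most likely to fail**

Step 7. The carbene may add to the aliphatic aldehyde instead; its enaminol can expel the aryloxide on the α-carbon (internal redox to an aryl arylacetate). The amine may also start an intramolecular aldol of the enolisable aldehyde onto the aryl aldehyde. Either path consumes the dialdehyde without forming C3–C4. The fallback sets out from dialdehyde 8 and makes the same bond by reductive ketyl coupling: SmI2 in THF with t-BuOH at −78 °C (intramolecular pinacol coupling) should give 5-benzyloxy-2-(4-benzyloxy-3-methoxyphenyl)-7-methoxychromane-3,4-diol F1 as a diastereomer mixture. Oxidation of both carbinols with 2-iodoxybenzoic acid in DMSO, which does not cleave glycols, should give dione 10, which tautomerises, so the route is rejoined at flavonol 11.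

Step 6. After the first oxidation the hydroxy aldehyde may close to a seven-membered lactol that is oxidised on to a lactone, and the doubly activated α-CH of the new aldehyde may enolise and degrade during work-up. The fallback sets out from diol 7 and oxidises in two chemoselective stages. Activated MnO2 in CH2Cl2 at rt should oxidise only the benzylic alcohol and give 2-benzyloxy-6-[1-(4-benzyloxy-3-methoxyphenyl)-2-hydroxyethoxy]-4-methoxybenzaldehyde F2, which is stable and can be purified. Parikh–Doering oxidation of the remaining primary alcohol (SO3·pyridine, DMSO, iPr2NEt, 0 °C) then returns to dialdehyde 8, which is taken into step 7 without storage.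

Step 4. The chelated phenol may be too poor a nucleophile, so that the activated alcohol is intercepted by the hydrazide anion or is not consumed. The fallback sets out from mandelate 5 and replaces the redox condensation by a phenoxide alkylation. PBr3 in CH2Cl2 at 0 °C should give benzyl 2-bromo-2-(4-benzyloxy-3-methoxyphenyl)acetate F3, a doubly activated secondary bromide that is used crude. SN2 alkylation of phenol 3 with it (K2CO3, DMF, rt) returns to ester 6.

**Further compounds**
F1 | step 7 | 5-benzyloxy-2-(4-benzyloxy-3-methoxyphenyl)-7-methoxychromane-3,4-diol (racemic, mixture of diastereomers) | COc1cc(ccc1OCc1ccccc1)C1Oc2cc(OC)cc(OCc3ccccc3)c2C(O)C1O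
F2 | step 6 | racemic 2-benzyloxy-6-[1-(4-benzyloxy-3-methoxyphenyl)-2-hydroxyethoxy]-4-methoxybenzaldehyde | O=Cc1c(OCc2ccccc2)cc(OC)cc1OC(CO)c1ccc(OCc2ccccc2)c(OC)c1
F3 | step 4 | racemic benzyl 2-bromo-2-(4-benzyloxy-3-methoxyphenyl)acetate | COc1cc(C(Br)C(=O)OCc2ccccc2)ccc1OCc1ccccc1
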